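**Retrosynthetic overview**

- The strategy rests on the ring fusion carbons C4a and C8a of the naphthazarin. Each lies between an oxygen-bearing carbon of ring A (C5, C8) and an oxygen-bearing carbon of ring B (C4, C1), so ring B can be welded onto an intact 3,6-dioxygenated benzyne by forming C4–C4a and C1–C8a together.
- Late disconnections: the two ring A MOM ethers, then the C1' ester C–O bond (Steglich), then the ring B quinone from a 4-silyloxy-1-naphthol.
- Key disconnection: ring B by aryne (4+2) cycloaddition onto a 4-substituted 2-silyloxyfuran, with opening of the oxa bridge.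
- The silyloxyfuran comes from a butenolide, made by oxidising a 5-silylfuran. The silyl handle is placed on 3-furaldehyde first, so the position of the lactone carbonyl does not depend on lithiating the elaborated furan. C1'–C2' and the C1' stereocentre come from an asymmetric alkenylzinc addition.
- Ring order: ring A is bought (bromohydroquinone), the furan supplies C1–C4, and ring B is the only ring formed, in the key step.

Key step: step 8

Assumption: the two quinone tautomers of the free naphthazarin interconvert rapidly, so the ring B quinone drawn for the target and its ring A tautomer are treated as one compound; ring atoms are numbered as in the target naphthoquinone with the side chain on C2.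

**Route**

Step 1
Reactants: 1 3-furaldehyde
Product: 4 5-(trimethylsilyl)furan-3-carbaldehyde, via lithium morpholino alkoxide 2 (not isolated), via C5-lithiated alkoxide 3 (not isolated)
Conditions: morpholine, n-BuLi, THF, −78 °C; 1; s-BuLi, −78 °C; TMSCl, −78 °C to rt; dilute aq. HCl work-up
Reagents that add atoms: chlorotrimethylsilane C[Si](C)(C)Cl
Why: In situ protection of the aldehyde as a lithium α-amino alkoxide followed by metalation is expected to occur at the open furan α-position C5, because the bulky, non-chelating morpholine aminal shields C2; silyl quench and hydrolysis of the aminal then return the aldehyde.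

Step 2
Reactants: 5 2-methylbut-3-yn-2-ol
Product: 6 triethyl[(2-methylbut-3-yn-2-yl)oxy]silane
Conditions: TESCl, imidazole, DMAP (cat.), DMF, rt
Reagents that add atoms: chlorotriethylsilane CC[Si](Cl)(CC)CC
Why: Standard silylation of a tertiary propargylic alcohol, needed so that the hydroxyl does not consume borane or zinc reagent in step 3.

Step 3
Reactants: 6 triethyl[(2-methylbut-3-yn-2-yl)oxy]silane; 4 5-(trimethylsilyl)furan-3-carbaldehyde
Product: 9 (1R,2E)-4-methyl-4-(triethylsilyloxy)-1-[5-(trimethylsilyl)furan-3-yl]pent-2-en-1-ol, via alkenyldicyclohexylborane 7 (not isolated), via alkenyl(ethyl)zinc 8 (not isolated)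
Conditions: BH3·SMe2, cyclohexene, toluene, 0 °C (gives Cy2BH); 6, 0 °C to rt; Et2Zn, −78 °C; (2R)-(+)-3-exo-morpholinoisoborneol (5 mol%), 4, −10 °C; aq. NH4Cl
Reagents that add atoms: none
Why: Catalytic asymmetric alkenylzinc addition to an aldehyde: syn hydroboration of the terminal alkyne fixes the E geometry, boron-to-zinc exchange gives 8, and the zinc amino alkoxide from the (2R) ligand should deliver the alkenyl group to the Re face of the aldehyde to set C1' as R (the (2S) ligand is the one that directs Si-face delivery to aryl aldehydes), the configuration to be confirmed by MTPA ester analysis before continuing.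

Step 4
Reactants: 9 (1R,2E)-4-methyl-4-(triethylsilyloxy)-1-[5-(trimethylsilyl)furan-3-yl]pent-2-en-1-ol
Product: 10 4-[(1R,2E)-1-(tert-butyldimethylsilyloxy)-4-methyl-4-(triethylsilyloxy)pent-2-en-1-yl]-2-(trimethylsilyl)furan
Conditions: TBSCl, imidazole, DMF, rt
Reagents that add atoms: tert-butyldimethylsilyl chloride CC(C)(C)[Si](C)(C)Cl
Why: Standard silylation of a secondary allylic alcohol, giving a C1' ether robust enough for the peracid, amide base and oxidation steps that follow.

Step 5
Reactants: 10 4-[(1R,2E)-1-(tert-butyldimethylsilyloxy)-4-methyl-4-(triethylsilyloxy)pent-2-en-1-yl]-2-(trimethylsilyl)furan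
Product: 12 4-[(1R,2E)-1-(tert-butyldimethylsilyloxy)-4-methyl-4-(triethylsilyloxy)pent-2-en-1-yl]furan-2(5H)-one, via 2-hydroxyfuran tautomer 11 (not isolated)
Conditions: CH3CO3H (35% in AcOH), NaOAc, CH2Cl2, 0 °C to rt; aq. Na2S2O3/NaHCO3
Reagents that add atoms: peracetic acid CC(=O)OO
Why: Peracid oxidation of a 2-silylfuran (oxidative ipso desilylation) puts the oxygen on the silyl-bearing carbon and 11 tautomerises to the conjugated butenolide, so the carbonyl ends up regiospecifically on the carbon remote from the side chain, while the hindered, electron-poor side-chain alkene should be epoxidised far more slowly than the silylfuran.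

Step 6
Reactants: 12 4-[(1R,2E)-1-(tert-butyldimethylsilyloxy)-4-methyl-4-(triethylsilyloxy)pent-2-en-1-yl]furan-2(5H)-one
Product: 13 2-(tert-butyldimethylsilyloxy)-4-[(1R,2E)-1-(tert-butyldimethylsilyloxy)-4-methyl-4-(triethylsilyloxy)pent-2-en-1-yl]furan
Conditions: TBSOTf, Et3N, CH2Cl2, 0 °C
Reagents that add atoms: tert-butyldimethylsilyl triflate CC(C)(C)[Si](C)(C)OS(=O)(=O)C(F)(F)F
Why: Soft enolisation of a butenolide (silyl triflate and amine) is the standard route to 2-silyloxyfurans, since O-silylation and loss of a ring C5 proton restore the aromatic furan, whereas removal of the hindered C1' hydrogen would give a non-aromatic dienol ether and is not expected, so C1' stays intact.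

Step 7
Reactants: 14 bromohydroquinone
Product: 15 2-bromo-1,4-bis(methoxymethoxy)benzene
Conditions: MOMCl, i-Pr2NEt, CH2Cl2, 0 °C to rt
Reagents that add atoms: chloromethyl methyl ether COCCl
Why: Standard acetal protection of both phenols, which also provides the ortho-directing oxygen groups that flank the future aryne.

Step 8
Reactants: 15 2-bromo-1,4-bis(methoxymethoxy)benzene (2.5 equiv); 13 2-(tert-butyldimethylsilyloxy)-4-[(1R,2E)-1-(tert-butyldimethylsilyloxy)-4-methyl-4-(triethylsilyloxy)pent-2-en-1-yl]furan
Product: 18 4-(tert-butyldimethylsilyloxy)-2-[(1R,2E)-1-(tert-butyldimethylsilyloxy)-4-methyl-4-(triethylsilyloxy)pent-2-en-1-yl]-5,8-bis(methoxymethoxy)naphthalen-1-ol, via aryne 16 (not isolated), via oxa-bridged cycloadduct 17 (not isolated)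
Conditions: LiN(i-Pr)2 (3 equiv), THF, −78 to 0 °C; aq. NH4Cl at 0 °C
Reagents that add atoms: none
Why: The amide removes the C3 hydrogen of 15, the only one flanked by bromine and an acetal oxygen, and the ortho-bromoaryllithium loses LiBr on warming to give the symmetric aryne 16. The electron-rich silyloxyfuran 13 traps 16 through its C2 and C5 termini in an aryne–furan Diels–Alder reaction, the closest known reaction type being the cycloaddition of arynes to 2-alkoxy- and 2-silyloxyfurans that gives 4-oxygenated 1-naphthols. Ring B is closed as a six-membered ring by this concerted (4+2) addition, which forms C4–C4a and C1–C8a in one event; the bridgehead silyl ketal of 17 then opens by donation from the silyloxy oxygen and loss of the other bridgehead hydrogen aromatises ring B, so the furan oxygen becomes the C1 naphthol. No lasting stereocentre is created (the two bridgehead centres of 17, formed as a mixture, are erased) and C1' is a spectator. Regioselectivity is not needed because both aryne carbons have identical ortho acetal neighbours, and the aromatic diene should outcompete the hindered, electron-poor side-chain alkene for the aryne. An excess of 15 and base is used because amide addition to the aryne competes, and the cold quench limits base-induced loss of the C1' silyloxy group from the ortho-naphthoxide.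

Step 9
Reactants: 18 4-(tert-butyldimethylsilyloxy)-2-[(1R,2E)-1-(tert-butyldimethylsilyloxy)-4-methyl-4-(triethylsilyloxy)pent-2-en-1-yl]-5,8-bis(methoxymethoxy)naphthalen-1-ol
Product: 19 2-[(1R,2E)-1-(tert-butyldimethylsilyloxy)-4-methyl-4-(triethylsilyloxy)pent-2-en-1-yl]-5,8-bis(methoxymethoxy)naphthalene-1,4-dione
Conditions: PhI(OAc)2, MeCN/H2O (NaHCO3 buffer), 0 °C
Reagents that add atoms: none
Why: Hypervalent iodine oxidation of a para-silyloxy phenol to the para-quinone, in which two-electron oxidation of the free naphthol and loss of the silyl group from the resulting silyloxonium ion give the ring B quinone while the fully etherified ring A is not oxidised.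

Step 10
Reactants: 19 2-[(1R,2E)-1-(tert-butyldimethylsilyloxy)-4-methyl-4-(triethylsilyloxy)pent-2-en-1-yl]-5,8-bis(methoxymethoxy)naphthalene-1,4-dione
Product: 20 2-[(1R,2E)-1,4-dihydroxy-4-methylpent-2-en-1-yl]-5,8-bis(methoxymethoxy)naphthalene-1,4-dione
Conditions: HF·pyridine, pyridine, THF, 0 °C to rt
Reagents that add atoms: none
Why: Fluoride cleavage of silyl ethers under buffered, weakly acidic conditions should remove both the tertiary TES and the secondary TBS ether while the MOM acetals and the base-sensitive quinone are left alone.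

Step 11
Reactants: 20 2-[(1R,2E)-1,4-dihydroxy-4-methylpent-2-en-1-yl]-5,8-bis(methoxymethoxy)naphthalene-1,4-dione; 21 (R)-2-methylbutanoic acid
Product: 22 (1R,2E)-1-[5,8-bis(methoxymethoxy)-1,4-dioxo-1,4-dihydronaphthalen-2-yl]-4-hydroxy-4-methylpent-2-en-1-yl (2R)-2-methylbutanoate
Conditions: DCC, DMAP (cat.), CH2Cl2, 0 °C
Reagents that add atoms: none
Why: Steglich esterification acylates the secondary C1' alcohol through the N-acylpyridinium ion while the tertiary C4' alcohol is too hindered to react, and an α-alkyl acid without an α-heteroatom is not expected to epimerise at 0 °C with catalytic DMAP, so both stereocentres are carried through unchanged.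

Step 12
Reactants: 22 (1R,2E)-1-[5,8-bis(methoxymethoxy)-1,4-dioxo-1,4-dihydronaphthalen-2-yl]-4-hydroxy-4-methylpent-2-en-1-yl (2R)-2-methylbutanoate
Product: 23 (1R,2E)-1-(5,8-dihydroxy-1,4-dioxo-1,4-dihydronaphthalen-2-yl)-4-hydroxy-4-methylpent-2-en-1-yl (2R)-2-methylbutanoate (CNP0265539.1)
Conditions: MgBr2·OEt2, CH2Cl2/Et2O, 0 °C to rt; aq. NH4Cl/citric acid
Reagents that add atoms: none
Why: Lewis acid cleavage of aryl MOM ethers, in which magnesium chelated between each quinone carbonyl and the peri acetal oxygen activates the acetal towards bromide, so both MOM groups should leave at a temperature where the ester, the alkene and the tertiary allylic alcohol survive.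

**Compound list**

1 | 3-furaldehyde | O=Cc1ccoc1 | starting material
2 | lithium (furan-3-yl)(morpholin-4-yl)methanolate | [Li]OC(N1CCOCC1)c1ccoc1 | intermediate (not isolated)
3 | lithium (5-lithiofuran-3-yl)(morpholin-4-yl)methanolate | [Li]OC(N1CCOCC1)c1coc([Li])c1 | intermediate (not isolated)
4 | 5-(trimethylsilyl)furan-3-carbaldehyde | O=Cc1coc([Si](C)(C)C)c1 | intermediate
5 | 2-methylbut-3-yn-2-ol | C#CC(C)(C)O | starting material
6 | triethyl[(2-methylbut-3-yn-2-yl)oxy]silane | C#CC(C)(C)O[Si](CC)(CC)CC | intermediate
7 | dicyclohexyl[(E)-3-methyl-3-(triethylsilyloxy)but-1-en-1-yl]borane | CC[Si](CC)(CC)OC(C)(C)/C=C/B(C1CCCCC1)C1CCCCC1 | intermediate (not isolated)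
8 | ethyl[(E)-3-methyl-3-(triethylsilyloxy)but-1-en-1-yl]zinc | CC[Zn]/C=C/C(C)(C)O[Si](CC)(CC)CC | intermediate (not isolated)
9 | (1R,2E)-4-methyl-4-(triethylsilyloxy)-1-[5-(trimethylsilyl)furan-3-yl]pent-2-en-1-ol | O[C@H](/C=C/C(C)(C)O[Si](CC)(CC)CC)c1coc([Si](C)(C)C)c1 | intermediate
10 | 4-[(1R,2E)-1-(tert-butyldimethylsilyloxy)-4-methyl-4-(triethylsilyloxy)pent-2-en-1-yl]-2-(trimethylsilyl)furan | CC(C)(C)[Si](C)(C)O[C@H](/C=C/C(C)(C)O[Si](CC)(CC)CC)c1coc([Si](C)(C)C)c1 | intermediate
11 | 4-[(1R,2E)-1-(tert-butyldimethylsilyloxy)-4-methyl-4-(triethylsilyloxy)pent-2-en-1-yl]furan-2-ol | CC(C)(C)[Si](C)(C)O[C@H](/C=C/C(C)(C)O[Si](CC)(CC)CC)c1coc(O)c1 | intermediate (not isolated)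
12 | 4-[(1R,2E)-1-(tert-butyldimethylsilyloxy)-4-methyl-4-(triethylsilyloxy)pent-2-en-1-yl]furan-2(5H)-one | CC(C)(C)[Si](C)(C)O[C@H](/C=C/C(C)(C)O[Si](CC)(CC)CC)C1=CC(=O)OC1 | intermediate
13 | 2-(tert-butyldimethylsilyloxy)-4-[(1R,2E)-1-(tert-butyldimethylsilyloxy)-4-methyl-4-(triethylsilyloxy)pent-2-en-1-yl]furan | CC(C)(C)[Si](C)(C)O[C@H](/C=C/C(C)(C)O[Si](CC)(CC)CC)c1coc(O[Si](C)(C)C(C)(C)C)c1 | intermediate (key-step precursor)
14 | bromohydroquinone | Oc1ccc(O)c(Br)c1 | starting material
15 | 2-bromo-1,4-bis(methoxymethoxy)benzene | COCOc1ccc(OCOC)c(Br)c1 | intermediate (key-step precursor)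
16 | 3,6-bis(methoxymethoxy)benzyne | COCOC1=CC=C(OCOC)C#C1 | intermediate (not isolated)
17 | 1-(tert-butyldimethylsilyloxy)-3-[(1R,2E)-1-(tert-butyldimethylsilyloxy)-4-methyl-4-(triethylsilyloxy)pent-2-en-1-yl]-5,8-bis(methoxymethoxy)-1,4-dihydro-1,4-epoxynaphthalene (bridgehead epimers) | CC(C)(C)[Si](C)(C)O[C@H](/C=C/C(C)(C)O[Si](CC)(CC)CC)C1=CC2(O[Si](C)(C)C(C)(C)C)OC1c1c(OCOC)ccc(OCOC)c12 | intermediate (not isolated)
18 | 4-(tert-butyldimethylsilyloxy)-2-[(1R,2E)-1-(tert-butyldimethylsilyloxy)-4-methyl-4-(triethylsilyloxy)pent-2-en-1-yl]-5,8-bis(methoxymethoxy)naphthalen-1-ol | CC(C)(C)[Si](C)(C)O[C@H](/C=C/C(C)(C)O[Si](CC)(CC)CC)c1cc(O[Si](C)(C)C(C)(C)C)c2c(OCOC)ccc(OCOC)c2c1O | intermediate (key-step product)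
19 | 2-[(1R,2E)-1-(tert-butyldimethylsilyloxy)-4-methyl-4-(triethylsilyloxy)pent-2-en-1-yl]-5,8-bis(methoxymethoxy)naphthalene-1,4-dione | CC(C)(C)[Si](C)(C)O[C@H](/C=C/C(C)(C)O[Si](CC)(CC)CC)C1=CC(=O)c2c(OCOC)ccc(OCOC)c2C1=O | intermediate
20 | 2-[(1R,2E)-1,4-dihydroxy-4-methylpent-2-en-1-yl]-5,8-bis(methoxymethoxy)naphthalene-1,4-dione | O[C@H](/C=C/C(C)(C)O)C1=CC(=O)c2c(OCOC)ccc(OCOC)c2C1=O | intermediate
21 | (R)-2-methylbutanoic acid | CC[C@@H](C)C(=O)O | starting material
22 | (1R,2E)-1-[5,8-bis(methoxymethoxy)-1,4-dioxo-1,4-dihydronaphthalen-2-yl]-4-hydroxy-4-methylpent-2-en-1-yl (2R)-2-methylbutanoate | CC[C@@H](C)C(=O)O[C@H](/C=C/C(C)(C)O)C1=CC(=O)c2c(OCOC)ccc(OCOC)c2C1=O | intermediate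
23 | (1R,2E)-1-(5,8-dihydroxy-1,4-dioxo-1,4-dihydronaphthalen-2-yl)-4-hydroxy-4-methylpent-2-en-1-yl (2R)-2-methylbutanoate (CNP0265539.1) | CC[C@@H](C)C(=O)O[C@H](/C=C/C(C)(C)O)C1=CC(=O)c2c(O)ccc(O)c2C1=O | target

**Step count**

Total: 12 steps. Longest linear sequence: 10 steps (steps 1, 3, 4, 5, 6, 8, 9, 10, 11, 12 from 3-furaldehyde).

**Steps most likely to fail, with fallbacks**

1. Step 8 (aryne cycloaddition). What may go wrong: the aryne may be intercepted by the amide or by its own aryllithium precursor before the furan reacts; the base may attack the silyl dienol ether; or the ortho-naphthoxide may lose the C1' silyloxy group on warming (quinone-methide pathway), which would erode C1'. Fallback: release the same aryne by halogen–lithium exchange at −78 °C with no amide present. Setting out from bromide 15, LiN(i-Pr)2 is added at −78 °C in the presence of B(Oi-Pr)3, so the ortho-bromoaryllithium is trapped before it loses LiBr; oxidation with H2O2 should then give 2-bromo-3,6-bis(methoxymethoxy)phenol F1. Triflation (Tf2O, pyridine, CH2Cl2) gives 2-bromo-3,6-bis(methoxymethoxy)phenyl trifluoromethanesulfonate F2. Treatment of F2 with n-BuLi in THF at −78 °C in the presence of furan 13 should generate aryne 16 by bromine–lithium exchange and loss of triflate. Cycloaddition gives 17, and brief exposure to silica gel or a trace of acetic acid opens any surviving bridged ketal, so the fallback rejoins the route at naphthol 18.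

2. Step 12 (MOM cleavage as last step). What may go wrong: Lewis acid ionisation of the tertiary allylic alcohol (allylic transposition or elimination) or of the allylic ester, or incomplete removal of the second acetal. Fallback: change the order so that neither the free tertiary alcohol nor the ester meets the Lewis acid. Setting out from quinone 19, MgBr2·OEt2 cleavage of the two peri MOM ethers while both side-chain oxygens are still silylated should give 2-[(1R,2E)-1-(tert-butyldimethylsilyloxy)-4-methyl-4-(triethylsilyloxy)pent-2-en-1-yl]-5,8-dihydroxynaphthalene-1,4-dione F3. HF·pyridine then gives 2-[(1R,2E)-1,4-dihydroxy-4-methylpent-2-en-1-yl]-5,8-dihydroxynaphthalene-1,4-dione F4. Steglich acylation of F4 with acid 21 (DCC, catalytic DMAP, CH2Cl2, 0 °C) should be selective for the secondary C1' alcohol, since the chelated naphthazarin hydroxyls and the tertiary alcohol are unreactive, and leads directly to target 23.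

3. Step 5 (peracid oxidation of the silylfuran). What may go wrong: competing epoxidation of the side-chain alkene, acid-induced loss of the tertiary TES ether, or oxidative opening of the furan to an enedione instead of clean ipso oxidation. Fallback: use singlet oxygen instead of a peracid. Setting out from silylfuran 10, photooxygenation (O2, tetraphenylporphyrin, hν, CH2Cl2, −78 °C) should convert the silyl-bearing carbon into the lactone carbonyl and give 4-[(1R,2E)-1-(tert-butyldimethylsilyloxy)-4-methyl-4-(triethylsilyloxy)pent-2-en-1-yl]-5-hydroxyfuran-2(5H)-one F5. NaBH4 in EtOH at 0 °C reduces the masked aldehyde of F5, and mildly acidic work-up relactonises to butenolide 12, where the route resumes.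

**Further compounds**

F1 | step 8 | 2-bromo-3,6-bis(methoxymethoxy)phenol | Oc1c(Br)c(OCOC)ccc1OCOC
F2 | step 8 | 2-bromo-3,6-bis(methoxymethoxy)phenyl trifluoromethanesulfonate | O=S(=O)(Oc1c(Br)c(OCOC)ccc1OCOC)C(F)(F)F
F3 | step 12 | 2-[(1R,2E)-1-(tert-butyldimethylsilyloxy)-4-methyl-4-(triethylsilyloxy)pent-2-en-1-yl]-5,8-dihydroxynaphthalene-1,4-dione | CC(C)(C)[Si](C)(C)O[C@H](/C=C/C(C)(C)O[Si](CC)(CC)CC)C1=CC(=O)c2c(O)ccc(O)c2C1=O
F4 | step 12 | 2-[(1R,2E)-1,4-dihydroxy-4-methylpent-2-en-1-yl]-5,8-dihydroxynaphthalene-1,4-dione | O[C@H](/C=C/C(C)(C)O)C1=CC(=O)c2c(O)ccc(O)c2C1=O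
F5 | step 5 | 4-[(1R,2E)-1-(tert-butyldimethylsilyloxy)-4-methyl-4-(triethylsilyloxy)pent-2-en-1-yl]-5-hydroxyfuran-2(5H)-one | CC(C)(C)[Si](C)(C)O[C@H](/C=C/C(C)(C)O[Si](CC)(CC)CC)C1=CC(=O)OC1O
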